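Everything rests on reading ring C oxygen O1, ring A carbons C8a and C8, benzylic C1'', stereocentre C2'' and isopropenyl carbon C3'' as six contiguous atoms, that is, as an opened 3-prenyl-3,4-dihydrocoumarin. Cutting that lactone at C1''–C2'' and O1–C3'' gives an o-quinone methide and an azolium enolate. One carbene-catalysed annulation thus forges the side-chain C–C bond, sets (R)-C2'' and marks the single phloroglucinol oxygen that becomes O1, so 8- rather than 6-substitution is locked. Its precursors are a bis-MOM 2-(tosylmethyl)phenol and racemic 2-chloro-5-methylhex-4-enal. Lactone-to-isopropenyl conversion, chromone closure and a rhodium-catalysed arylation that sets (S)-C2 complete the flavanone.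

Key step: step 5

Assumption: the sense of induction of the triazolium salt (step 5) and of the bisphosphine (step 13) is assigned by analogy with related azolium enolate annulations and cyclic enone arylations; both antipodes of each are available, so the enantiomer that delivers (2''R) and (2S) is the one meant.

Step 1
Reactants: 1 2,4,6-trihydroxybenzaldehyde
Product: 2 2-hydroxy-4,6-bis(methoxymethoxy)benzaldehyde
Conditions: MOMCl (2.2 equiv), iPr2NEt (2.5 equiv), CH2Cl2, 0 °C to rt
Reagents that add atoms: chloromethyl methyl ether (MOMCl), COCCl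
Why: Base-mediated O-alkylation (MOM ether formation) should stop at the bis-ether because the last ortho hydroxyl is locked in a hydrogen bond to the formyl oxygen and is far less nucleophilic.

Step 2
Reactants: 2 2-hydroxy-4,6-bis(methoxymethoxy)benzaldehyde
Product: 4 3,5-bis(methoxymethoxy)-2-(tosylmethyl)phenol, via salicyl alcohol 3 (not isolated)
Conditions: NaBH4 (0.6 equiv), THF–H2O, 0 °C, short contact; then TolSO2Na (3 equiv), AcOH to pH 4, 0 °C to rt
Reagents that add atoms: sodium p-toluenesulfinate, Cc1ccc(cc1)S(=O)[O-].[Na+]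
Why: Borohydride reduction gives salicyl alcohol 3, whose benzylic C–O bond ionises under mild acid thanks to three oxygen donors, and the soft sulfinate sulfur captures the cation in an SN1-type substitution to a stable sulfone, while pH 4 at room temperature spares aryl MOM ethers and the labile 3 is never handled.

Step 3
Reactants: 5 2-methylbut-3-en-2-ol; 6 ethyl vinyl ether
Product: 8 5-methylhex-4-enal, via allyl vinyl ether 7 (not isolated)
Conditions: 6 (excess, neat), H3PO4 (cat.), sealed vessel, 150 °C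
Reagents that add atoms: none
Why: Acid-catalysed vinyl ether exchange followed by a Claisen rearrangement (Saucy–Marbet-type protocol) moves the oxygen-bound allyl unit of 7 through a [3,3] shift to carbon and leaves the trisubstituted prenyl alkene and the aldehyde.

Step 4
Reactants: 8 5-methylhex-4-enal
Product: 9 (±)-2-chloro-5-methylhex-4-enal
Conditions: NCS (1.05 equiv), DL-proline (10 mol %), CH2Cl2, 0 °C to rt; pentane, filtration, used without storage
Reagents that add atoms: N-chlorosuccinimide, O=C1CCC(=O)N1Cl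
Why: Enamine-catalysed α-chlorination works because the proline enamine outcompetes the trisubstituted alkene for NCS, and a racemate suffices since this centre becomes planar in step 5.

Step 5
Reactants: 4 3,5-bis(methoxymethoxy)-2-(tosylmethyl)phenol; 9 (±)-2-chloro-5-methylhex-4-enal
Product: 13 (3R)-5,7-bis(methoxymethoxy)-3-(3-methylbut-2-enyl)-3,4-dihydrocoumarin, via o-quinone methide 10 (not isolated), via azolium enolate 11 (not isolated), via acyl azolium phenoxide 12 (not isolated)
Conditions: (5aS,10bR)-2-mesityl-5a,10b-dihydro-4H,6H-indeno[2,1-b][1,2,4]triazolo[4,3-d][1,4]oxazin-2-ium tetrafluoroborate (10 mol %), Et3N (1.5 equiv), Cs2CO3 (1.2 equiv), 4 Å molecular sieves, toluene–THF, −20 °C to rt; 9 (1.5 equiv) present from the start, 4 added slowly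
Reagents that add atoms: the triazolium tetrafluoroborate, Cc1cc(C)c(c(C)c1)-[n+]1cn2[C@@H]3c4ccccc4C[C@@H]3OCc2n1.F[B-](F)(F)F (its carbene is bound only in 11 and 12 and leaves again; nothing from it stays in 13)
Why: Cs2CO3 deprotonates 4 and the phenoxide expels sulfinate in a 1,4-elimination to give 10, while the triazolylidene adds to the formyl group of 9 and loses HCl to give the (Z)-azolium enolate 11. The enolate α-carbon attacks the exocyclic CH2 of 10 (C1''–C2'' bond), which rearomatises ring A and gives phenoxide 12. That phenoxide attacks the acyl azolium carbonyl in a 6-exo-trig acyl substitution (O1–C3'' bond), closing the six-membered lactone and releasing the carbene, so the overall result is a formal inverse-demand hetero-[4+2]. The closest known reaction type is the carbene-catalysed annulation of azolium enolates with o-quinone methides generated in situ, which gives 3-substituted 3,4-dihydrocoumarins. C2'' is the only new stereocentre and is fixed by the aminoindanol backbone and the N-mesityl group, which shield one face of the planar enolate, so both enantiomers of 9 converge on one product. The step needs only enolate-face selectivity and chemoselectivity against self-reaction of 10: the unsubstituted CH2 terminus removes any diastereomer question, the two MOM-oxy donors temper 10, and slow heterogeneous release keeps its concentration low.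

Step 6
Reactants: 13 (3R)-5,7-bis(methoxymethoxy)-3-(3-methylbut-2-enyl)-3,4-dihydrocoumarin
Product: 15 (3R)-3-[2-hydroxy-4,6-bis(methoxymethoxy)benzyl]-6-methylhept-5-en-2-one, via Weinreb amide 14 (not isolated)
Conditions: MeNH(OMe)·HCl (1.5 equiv), iPrMgCl (3.0 equiv), THF, −20 °C; then MeMgBr (3 equiv), −20 to 0 °C; cold aq NH4Cl
Reagents that add atoms: methylmagnesium bromide, C[Mg]Br (acetyl methyl of 15); N,O-dimethylhydroxylamine hydrochloride, CNOC.Cl (N(OMe)Me of 14 only)
Why: Weinreb ketone synthesis in one flask: the magnesium amide opens the activated aryl ester by acyl substitution faster than it enolises it and thereby frees O1 as a phenoxide, and the chelated tetrahedral adduct from 14 and MeMgBr blocks a second addition, so C2'' is carried through unchanged.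

Step 7
Reactants: 15 (3R)-3-[2-hydroxy-4,6-bis(methoxymethoxy)benzyl]-6-methylhept-5-en-2-one
Product: 16 3,5-bis(methoxymethoxy)-2-[(2R)-5-methyl-2-(prop-1-en-2-yl)hex-4-enyl]phenol
Conditions: Ph3PCH3Br (3.6 equiv), KN(SiMe3)2 (3.5 equiv), THF, 0 °C; then 15, −78 to 0 °C
Reagents that add atoms: methyltriphenylphosphonium bromide, C[P+](c1ccccc1)(c1ccccc1)c1ccccc1.[Br-]
Why: Wittig methylenation with a lithium-free ylide in excess (one equivalent is taken by the phenol) converts the acetyl carbonyl into the isopropenyl group, and any competing enolisation should occur kinetically at the unhindered methyl side, so the tertiary C2''–H is left alone.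

Step 8
Reactants: 16 3,5-bis(methoxymethoxy)-2-[(2R)-5-methyl-2-(prop-1-en-2-yl)hex-4-enyl]phenol
Product: 17 2-hydroxy-4,6-bis(methoxymethoxy)-3-[(2R)-5-methyl-2-(prop-1-en-2-yl)hex-4-enyl]benzaldehyde
Conditions: anhydrous MgCl2 (2.5 equiv), Et3N (4 equiv), paraformaldehyde (6 equiv), THF, 65 °C; cold dilute acid wash
Reagents that add atoms: paraformaldehyde (as formaldehyde), C=O
Why: Casnati–Skattebøl ortho-formylation delivers formaldehyde within the magnesium phenoxide chelate only to a carbon ortho to the free phenol, and with C8 blocked by the side chain only C4a qualifies, whereas C6 between the two MOM ethers is not addressed.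

Step 9
Reactants: 17 2-hydroxy-4,6-bis(methoxymethoxy)-3-[(2R)-5-methyl-2-(prop-1-en-2-yl)hex-4-enyl]benzaldehyde
Product: 18 2-(1-hydroxyprop-2-ynyl)-3,5-bis(methoxymethoxy)-6-[(2R)-5-methyl-2-(prop-1-en-2-yl)hex-4-enyl]phenol (both carbinol epimers)
Conditions: HC≡CMgBr (3.5 equiv), THF, 0 °C to rt; aq NH4Cl at 0 °C; crude carried on
Reagents that add atoms: ethynylmagnesium bromide, C#C[Mg]Br
Why: Grignard 1,2-addition to the aldehyde after deprotonation of the phenol is reliable, and the new carbinol centre needs no control because it is oxidised in step 10.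

Step 10
Reactants: 18 2-(1-hydroxyprop-2-ynyl)-3,5-bis(methoxymethoxy)-6-[(2R)-5-methyl-2-(prop-1-en-2-yl)hex-4-enyl]phenol
Product: 21 5,7-bis(methoxymethoxy)-8-[(2R)-5-methyl-2-(prop-1-en-2-yl)hex-4-enyl]chromen-4-one, via ynone 19 (not isolated), via enaminone 20 (not isolated)
Conditions: activated MnO2 (15 equiv), CH2Cl2, rt; filtration through Celite; then Et2NH (1.5 equiv), EtOH, rt to 45 °C, concentration
Reagents that add atoms: diethylamine, CCNCC (held only in 20 and released again; nothing from it stays in 21)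
Why: MnO2 selectively oxidises the benzylic-propargylic alcohol, conjugate (aza-Michael) addition of Et2NH to the terminal ynone gives 20, and O1 then replaces the amine at the β-carbon by addition–elimination, a net 6-endo closure of ring C that shuts out the 5-exo benzofuranone pathway.

Step 11
Reactants: 22 4-bromoresorcinol
Product: 23 1-bromo-2,4-bis(methoxymethoxy)benzene
Conditions: MOMCl (2.5 equiv), iPr2NEt (3 equiv), CH2Cl2, 0 °C to rt
Reagents that add atoms: chloromethyl methyl ether (MOMCl), COCCl
Why: Standard MOM ether formation should take both phenols, since neither is deactivated by chelation.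

Step 12
Reactants: 23 1-bromo-2,4-bis(methoxymethoxy)benzene
Product: 26 2,4-bis(methoxymethoxy)phenylboronic acid, via aryllithium 24 (not isolated), via lithium borate 25 (not isolated)
Conditions: n-BuLi (1.05 equiv), THF, −78 °C; B(OMe)3 (1.5 equiv), −78 °C to rt; sat. aq NH4Cl
Reagents that add atoms: trimethyl borate, COB(OC)OC; water, O; n-butyllithium, CCCC[Li] (lithium of 24 and 25 only)
Why: Bromine–lithium exchange is faster than any MOM-directed deprotonation at −78 °C, and borate trapping followed by near-neutral hydrolysis then gives the boronic acid without loss of the acetals.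

Step 13
Reactants: 21 5,7-bis(methoxymethoxy)-8-[(2R)-5-methyl-2-(prop-1-en-2-yl)hex-4-enyl]chromen-4-one; 26 2,4-bis(methoxymethoxy)phenylboronic acid
Product: 27 (2S)-2-[2,4-bis(methoxymethoxy)phenyl]-5,7-bis(methoxymethoxy)-8-[(2R)-5-methyl-2-(prop-1-en-2-yl)hex-4-enyl]chroman-4-one
Conditions: [Rh(OH)(cod)]2 (3 mol %), (S)-(6,6'-dimethoxybiphenyl-2,2'-diyl)bis[bis(3,4,5-trifluorophenyl)phosphine] (6.6 mol %), 26 (3 equiv, in portions), toluene–H2O, 25–40 °C
Reagents that add atoms: none
Why: Hayashi–Miyaura asymmetric conjugate arylation, a reaction type established for chromones including 5,7-dioxygenated ones: transmetalation gives an aryl complex of monovalent rhodium, the electron-poor chiral bisphosphine selects the face of C2=C3 for carborhodation and so sets (2S) independently of the remote C2'', and hydrolysis of the oxa-π-allyl species near room temperature avoids opening of ring C.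

Step 14
Reactants: 27 (2S)-2-[2,4-bis(methoxymethoxy)phenyl]-5,7-bis(methoxymethoxy)-8-[(2R)-5-methyl-2-(prop-1-en-2-yl)hex-4-enyl]chroman-4-one
Product: 28 sophoraflavanone G, (2S)-2-(2,4-dihydroxyphenyl)-5,7-dihydroxy-8-[(2R)-5-methyl-2-(prop-1-en-2-yl)hex-4-enyl]chroman-4-one
Conditions: 3 M aq HCl (about a tenth by volume) in MeOH, N2, 0 °C to rt, not above 30 °C; NaHCO3 quench
Reagents that add atoms: none
Why: Acid-catalysed acetal exchange with methanol cleaves aryl MOM ethers at an acidity and temperature at which protonation of the trisubstituted and 1,1-disubstituted alkenes and opening of ring C are still slow, so both stereocentres should be retained.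

Compound list
1 | 2,4,6-trihydroxybenzaldehyde | O=Cc1c(O)cc(O)cc1O | starting material
2 | 2-hydroxy-4,6-bis(methoxymethoxy)benzaldehyde | O=Cc1c(O)cc(OCOC)cc1OCOC | intermediate
3 | 2-(hydroxymethyl)-3,5-bis(methoxymethoxy)phenol | OCc1c(O)cc(OCOC)cc1OCOC | intermediate
4 | 3,5-bis(methoxymethoxy)-2-[(4-methylphenyl)sulfonylmethyl]phenol | Cc1ccc(cc1)S(=O)(=O)Cc1c(O)cc(OCOC)cc1OCOC | intermediate
5 | 2-methylbut-3-en-2-ol | C=CC(C)(C)O | starting material
6 | ethyl vinyl ether | C=COCC | starting material
7 | 3-methyl-3-(vinyloxy)but-1-ene | C=COC(C)(C)C=C | intermediate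
8 | 5-methylhex-4-enal | CC(C)=CCCC=O | intermediate
9 | (±)-2-chloro-5-methylhex-4-enal | CC(C)=CCC(Cl)C=O | intermediate
10 | 3,5-bis(methoxymethoxy)-6-methylidenecyclohexa-2,4-dien-1-one | C=C1C(=O)C=C(OCOC)C=C1OCOC | intermediate
11 | (Z)-1-[(5aS,10bR)-2-mesityl-5a,10b-dihydro-4H,6H-indeno[2,1-b][1,2,4]triazolo[4,3-d][1,4]oxazin-2-ium-1-yl]-5-methylhexa-1,4-dien-1-olate | CC(C)=CC/C=C(\[O-])c1n2[C@@H]3c4ccccc4C[C@@H]3OCc2n[n+]1-c1c(C)cc(C)cc1C | intermediate
12 | zwitterion carrying the (2R)-2-[2-oxido-4,6-bis(methoxymethoxy)benzyl]-5-methylhex-4-enoyl group on C1 of the same triazolium | O=C([C@H](CC=C(C)C)Cc1c([O-])cc(OCOC)cc1OCOC)c1n2[C@@H]3c4ccccc4C[C@@H]3OCc2n[n+]1-c1c(C)cc(C)cc1C | intermediate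
13 | (3R)-5,7-bis(methoxymethoxy)-3-(3-methylbut-2-enyl)-3,4-dihydrocoumarin | O=C1[C@H](CC=C(C)C)Cc2c(OCOC)cc(OCOC)cc2O1 | intermediate
14 | (2R)-2-[2-hydroxy-4,6-bis(methoxymethoxy)benzyl]-N-methoxy-N,5-dimethylhex-4-enamide | CON(C)C(=O)[C@H](CC=C(C)C)Cc1c(O)cc(OCOC)cc1OCOC | intermediate
15 | (3R)-3-[2-hydroxy-4,6-bis(methoxymethoxy)benzyl]-6-methylhept-5-en-2-one | CC(=O)[C@H](CC=C(C)C)Cc1c(O)cc(OCOC)cc1OCOC | intermediate
16 | 3,5-bis(methoxymethoxy)-2-[(2R)-5-methyl-2-(prop-1-en-2-yl)hex-4-enyl]phenol | C=C(C)[C@H](CC=C(C)C)Cc1c(O)cc(OCOC)cc1OCOC | intermediate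
17 | 2-hydroxy-4,6-bis(methoxymethoxy)-3-[(2R)-5-methyl-2-(prop-1-en-2-yl)hex-4-enyl]benzaldehyde | C=C(C)[C@H](CC=C(C)C)Cc1c(O)c(C=O)c(OCOC)cc1OCOC | intermediate
18 | 2-(1-hydroxyprop-2-ynyl)-3,5-bis(methoxymethoxy)-6-[(2R)-5-methyl-2-(prop-1-en-2-yl)hex-4-enyl]phenol, both carbinol epimers | C=C(C)[C@H](CC=C(C)C)Cc1c(O)c(C(O)C#C)c(OCOC)cc1OCOC | intermediate
19 | 1-{2-hydroxy-4,6-bis(methoxymethoxy)-3-[(2R)-5-methyl-2-(prop-1-en-2-yl)hex-4-enyl]phenyl}prop-2-yn-1-one | C=C(C)[C@H](CC=C(C)C)Cc1c(O)c(C(=O)C#C)c(OCOC)cc1OCOC | intermediate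
20 | (E)-3-(diethylamino)-1-{2-hydroxy-4,6-bis(methoxymethoxy)-3-[(2R)-5-methyl-2-(prop-1-en-2-yl)hex-4-enyl]phenyl}prop-2-en-1-one | C=C(C)[C@H](CC=C(C)C)Cc1c(O)c(C(=O)/C=C/N(CC)CC)c(OCOC)cc1OCOC | intermediate
21 | 5,7-bis(methoxymethoxy)-8-[(2R)-5-methyl-2-(prop-1-en-2-yl)hex-4-enyl]chromen-4-one | C=C(C)[C@H](CC=C(C)C)Cc1c(OCOC)cc(OCOC)c2c1OC=CC2=O | intermediate
22 | 4-bromoresorcinol | Oc1ccc(Br)c(O)c1 | starting material
23 | 1-bromo-2,4-bis(methoxymethoxy)benzene | COCOc1ccc(Br)c(OCOC)c1 | intermediate
24 | 2,4-bis(methoxymethoxy)phenyllithium | [Li]c1ccc(OCOC)cc1OCOC | intermediate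
25 | lithium [2,4-bis(methoxymethoxy)phenyl]trimethoxyborate | [Li+].CO[B-](OC)(OC)c1ccc(OCOC)cc1OCOC | intermediate
26 | 2,4-bis(methoxymethoxy)phenylboronic acid | OB(O)c1ccc(OCOC)cc1OCOC | intermediate
27 | (2S)-2-[2,4-bis(methoxymethoxy)phenyl]-5,7-bis(methoxymethoxy)-8-[(2R)-5-methyl-2-(prop-1-en-2-yl)hex-4-enyl]chroman-4-one | C=C(C)[C@H](CC=C(C)C)Cc1c(OCOC)cc(OCOC)c2c1O[C@H](c1ccc(OCOC)cc1OCOC)CC2=O | intermediate
28 | sophoraflavanone G | C=C(C)[C@H](CC=C(C)C)Cc1c(O)cc(O)c2c1O[C@H](c1ccc(O)cc1O)CC2=O | target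

Total step count: 14.
Longest linear sequence: 10 steps (1, 2, 5, 6, 7, 8, 9, 10, 13, 14).

Steps most likely to fail

Step 5. The quinone methide may oligomerise or be trapped by the carbene. The phenol may be O-acylated by the acyl azolium before sulfinate is lost. Facial selectivity on a purely aliphatic enolate may also be poor. The fallback sets C2'' by an Evans alkylation and uses no quinone methide; it sets out from 2 and comes back at 13.
- Silylation of 2 (TBSCl, imidazole, DMF) gives 2-(tert-butyldimethylsilyloxy)-4,6-bis(methoxymethoxy)benzaldehyde F1.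
- Wittig olefination with benzyl (triphenylphosphoranylidene)acetate gives the benzyl (E)-cinnamate F2.
- H2 over Pd/C saturates the alkene and cleaves the benzyl ester to the 3-arylpropanoic acid F3.
- Activation with pivaloyl chloride and Et3N, then acylation of lithiated (R)-4-benzyloxazolidin-2-one, gives the imide F4.
- NaN(SiMe3)2 and then prenyl bromide at −78 °C alkylate the chelated (Z)-enolate on the face away from the benzyl group to give the (2R)-prenylated imide F5.
- Bu4NF buffered with AcOH frees the phenoxide, which attacks the exocyclic imide carbonyl, expels the auxiliary and closes lactone 13.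

Step 13. Protodeboronation of the electron-rich, ortho-substituted boronic acid may outrun transmetalation. Insertion may be slow for the hindered aryl group. Retro-oxa-Michael opening may erode C2. The fallback builds ring C from a chalcone and brings in ring B as an aldehyde; it sets out from 17 and comes back at 27.
- MeMgBr adds to 17 to give the 1-arylethanol F6, and MnO2 oxidises it to the 2-hydroxyacetophenone F7.
- Aryllithium 24 is quenched with DMF to give 2,4-bis(methoxymethoxy)benzaldehyde F8.
- Claisen–Schmidt condensation of F7 with F8 (KOH, EtOH) gives the (E)-2'-hydroxychalcone F9.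
- NaOAc in refluxing EtOH closes ring C by oxa-Michael addition to 27 and its (2R) epimer F10.
- These two are diastereomers because C2'' is fixed, so they are separated by preparative HPLC, and F10 is returned to the equilibration through F9.

Step 14. Acid may promote addition of the freed 7-hydroxyl (or of methanol) to the side-chain alkenes. Ring C may open reversibly with epimerisation at C2 once the electron-rich ring B is unmasked. The fallback avoids Brønsted acid by exchanging acetal for silyl groups; it sets out from 27 and ends at 28. Me3SiOTf and 2,2'-bipyridyl in MeCN at 0 °C replace each aryl MOM group by trimethylsilyl to give the tetrakis(trimethylsilyl) ether F11. Addition of water then hydrolyses the aryl silyl ethers at neutral pH to 28.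

Further compounds
F1 | step 5 | 2-(tert-butyldimethylsilyloxy)-4,6-bis(methoxymethoxy)benzaldehyde | O=Cc1c(O[Si](C)(C)C(C)(C)C)cc(OCOC)cc1OCOC
F2 | step 5 | benzyl (E)-3-[2-(tert-butyldimethylsilyloxy)-4,6-bis(methoxymethoxy)phenyl]acrylate | O=C(/C=C/c1c(O[Si](C)(C)C(C)(C)C)cc(OCOC)cc1OCOC)OCc1ccccc1
F3 | step 5 | 3-[2-(tert-butyldimethylsilyloxy)-4,6-bis(methoxymethoxy)phenyl]propanoic acid | OC(=O)CCc1c(O[Si](C)(C)C(C)(C)C)cc(OCOC)cc1OCOC
F4 | step 5 | (4R)-4-benzyl-3-{3-[2-(tert-butyldimethylsilyloxy)-4,6-bis(methoxymethoxy)phenyl]propanoyl}oxazolidin-2-one | O=C(CCc1c(O[Si](C)(C)C(C)(C)C)cc(OCOC)cc1OCOC)N1[C@H](Cc2ccccc2)COC1=O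
F5 | step 5 | (4R)-4-benzyl-3-{(2R)-2-[2-(tert-butyldimethylsilyloxy)-4,6-bis(methoxymethoxy)benzyl]-5-methylhex-4-enoyl}oxazolidin-2-one | O=C([C@H](CC=C(C)C)Cc1c(O[Si](C)(C)C(C)(C)C)cc(OCOC)cc1OCOC)N1[C@H](Cc2ccccc2)COC1=O
F6 | step 13 | 2-(1-hydroxyethyl)-3,5-bis(methoxymethoxy)-6-[(2R)-5-methyl-2-(prop-1-en-2-yl)hex-4-enyl]phenol, both carbinol epimers | C=C(C)[C@H](CC=C(C)C)Cc1c(O)c(C(C)O)c(OCOC)cc1OCOC
F7 | step 13 | 1-{2-hydroxy-4,6-bis(methoxymethoxy)-3-[(2R)-5-methyl-2-(prop-1-en-2-yl)hex-4-enyl]phenyl}ethanone | C=C(C)[C@H](CC=C(C)C)Cc1c(O)c(C(C)=O)c(OCOC)cc1OCOC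
F8 | step 13 | 2,4-bis(methoxymethoxy)benzaldehyde | O=Cc1ccc(OCOC)cc1OCOC
F9 | step 13 | (E)-3-[2,4-bis(methoxymethoxy)phenyl]-1-{2-hydroxy-4,6-bis(methoxymethoxy)-3-[(2R)-5-methyl-2-(prop-1-en-2-yl)hex-4-enyl]phenyl}prop-2-en-1-one | C=C(C)[C@H](CC=C(C)C)Cc1c(O)c(C(=O)/C=C/c2ccc(OCOC)cc2OCOC)c(OCOC)cc1OCOC
F10 | step 13 | (2R)-2-[2,4-bis(methoxymethoxy)phenyl]-5,7-bis(methoxymethoxy)-8-[(2R)-5-methyl-2-(prop-1-en-2-yl)hex-4-enyl]chroman-4-one | C=C(C)[C@H](CC=C(C)C)Cc1c(OCOC)cc(OCOC)c2c1O[C@@H](c1ccc(OCOC)cc1OCOC)CC2=O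
F11 | step 14 | (2S)-2-[2,4-bis(trimethylsilyloxy)phenyl]-5,7-bis(trimethylsilyloxy)-8-[(2R)-5-methyl-2-(prop-1-en-2-yl)hex-4-enyl]chroman-4-one | C=C(C)[C@H](CC=C(C)C)Cc1c(O[Si](C)(C)C)cc(O[Si](C)(C)C)c2c1O[C@H](c1ccc(O[Si](C)(C)C)cc1O[Si](C)(C)C)CC2=O
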